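The pyranone ring (O1, C2, C3, C4, C4a, C8a) is disconnected at O1–C2. The C8 prenyl group is traced back to a 1,1-dimethylallyl group on O1, which exploits the ortho sequence C8–C8a–O1 of the benzene ring. The precursor is therefore an aryl tert-prenyl ether with a syn-aldol chain on C4a. Its C5 oxygen and carboxyl group are tied up as a dihydrocoumarin lactone. In one flask, heating moves the five-carbon unit from O1 to C8 by a [3,3] rearrangement and frees the phenol. PPh3/DIAD then closes the ring by SN2 inversion at C2, giving the trans-2,3-dimethylchromanone under kinetic control.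

Key step: step 7

Assumption: the antipodes named for the SEGPHOS ligand (step 2), the boron reagent (step 6) and the fallback catalysts are those expected by analogy with simpler substrates. The sense of induction is to be confirmed on the first chiral lactone and on the aldol product, and the other antipode is used if it proves opposite.

Step 1
Reactants: 1 3,5-dimethoxyphenol; 2 ethyl 3-oxohexanoate
Product: 3 5,7-dimethoxy-4-propyl-2H-chromen-2-one
Conditions: MeSO3H, 0 °C → rt
Reagents that add atoms: ethyl 3-oxohexanoate (2), CCCC(=O)CC(=O)OCC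
Why: Pechmann condensation (transesterification, intramolecular hydroxyalkylation ortho to the phenol oxygen, dehydration); the two ortho positions of the symmetric, doubly activated phenol are equivalent, so a single coumarin should form.

Step 2
Reactants: 3 5,7-dimethoxy-4-propyl-2H-chromen-2-one
Product: 5 (4R)-5,7-dimethoxy-4-propylchroman-2-one, via silyl ketene acetal 4 (not isolated)
Conditions: Cu(OAc)2·H2O (cat.), (S)-DTBM-SEGPHOS (cat.), MeSiH(OEt)2, PhMe, rt, no protic additive; then H2O
Reagents that add atoms: none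
Why: Ligand-controlled CuH-catalysed asymmetric conjugate reduction of a β,β-disubstituted unsaturated lactone: hydride is delivered to one face of C4 and sets the 4R centre (the later side-chain centre), and the product stays masked as silyl ketene acetal 4 until work-up, which should suppress 1,2-over-reduction.

Step 3
Reactants: 5 (4R)-5,7-dimethoxy-4-propylchroman-2-one; 6 propanoyl chloride
Product: 8 (4R)-7-hydroxy-5-methoxy-8-propanoyl-4-propylchroman-2-one, via 8-propanoyl dimethyl ether 7 (not isolated)
Conditions: AlCl3 (3 equiv), CH2Cl2, 0 °C → reflux; then ice-water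
Reagents that add atoms: propanoyl chloride (6), CCC(=O)Cl
Why: Friedel–Crafts acylation at C8, the less hindered of the two activated positions (C6 lies between two methoxy groups, the 5-OMe being turned towards it by the peri C4 substituent), followed by chelation-directed AlCl3 cleavage of the one methyl ether that is ortho to the new ketone.

Step 4
Reactants: 9 2-methylbut-3-en-2-ol; 10 di-tert-butyl dicarbonate
Product: 12 tert-butyl (2-methylbut-3-en-2-yl) carbonate, via lithium alkoxide 11 (not isolated)
Conditions: n-BuLi, THF, 0 °C; then Boc2O, 0 °C → rt; H2O work-up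
Reagents that add atoms: di-tert-butyl dicarbonate (10), CC(C)(C)OC(=O)OC(=O)OC(C)(C)C
Why: O-acylation of the lithium alkoxide of a tertiary allylic alcohol with Boc2O, a standard mixed-carbonate synthesis.

Step 5
Reactants: 8 (4R)-7-hydroxy-5-methoxy-8-propanoyl-4-propylchroman-2-one; 12 tert-butyl (2-methylbut-3-en-2-yl) carbonate
Product: 13 (4R)-5-methoxy-7-[(2-methylbut-3-en-2-yl)oxy]-8-propanoyl-4-propylchroman-2-one
Conditions: Pd(PPh3)4 (5 mol %), THF, 0 °C
Reagents that add atoms: tert-butyl (2-methylbut-3-en-2-yl) carbonate (12), C=CC(C)(C)OC(=O)OC(C)(C)C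
Why: Tsuji–Trost-type decarboxylative O-allylation: the liberated tert-butoxide deprotonates the phenol, and the phenoxide attacks the more substituted terminus of the 1,1-dimethyl-π-allylpalladium complex under kinetic control at low temperature, while the saturated acyl chain offers no path to premature cyclisation.

Step 6
Reactants: 13 (4R)-5-methoxy-7-[(2-methylbut-3-en-2-yl)oxy]-8-propanoyl-4-propylchroman-2-one; 14 acetaldehyde
Product: 17 (4R)-8-[(2S,3R)-3-hydroxy-2-methylbutanoyl]-5-methoxy-7-[(2-methylbut-3-en-2-yl)oxy]-4-propylchroman-2-one, via Z-enol borinate 15 (not isolated), via boron aldolate 16 (not isolated)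
Conditions: (−)-Ipc2BOTf [from (+)-α-pinene], i-Pr2NEt, CH2Cl2, −78 → 0 °C; MeCHO, −78 → −20 °C; pH 7 buffer–MeOH, then SiO2 (no peroxide)
Reagents that add atoms: acetaldehyde (14), CC=O
Why: Diisopinocampheylboron-mediated syn-aldol reaction: soft enolisation takes the ketone (more Lewis basic than the aryl lactone) to the Z-enol borinate 15, whose chair Zimmerman–Traxler transition state gives the syn relationship, while the Ipc ligands direct attack to the Si face of acetaldehyde and so set (2S,3R), that is the final C3 centre and the C2 carbinol that is to be inverted.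

Step 7
Reactants: 17 (4R)-8-[(2S,3R)-3-hydroxy-2-methylbutanoyl]-5-methoxy-7-[(2-methylbut-3-en-2-yl)oxy]-4-propylchroman-2-one
Product: 19 (4R,8S,9S)-5-methoxy-8,9-dimethyl-6-(3-methylbut-2-en-1-yl)-4-propyl-3,4,8,9-tetrahydro-2H,10H-pyrano[2,3-f]chromene-2,10-dione, via prenylated phenol 18 (not isolated)
Conditions: PhMe, 110 °C; cool to 0 °C, then PPh3, DIAD, 0 °C → rt (same flask)
Reagents that add atoms: none
Why: Heating triggers an aromatic Claisen [3,3] rearrangement of the aryl 1,1-dimethylallyl ether, in which the alkene terminus bonds to target C8, the only ortho carbon that carries hydrogen (migration to the acylated C4a is reversible and cannot rearomatise), and rearomatisation gives the linear prenyl group and the free O1–H of 18. PPh3/DIAD then activates the secondary C2 hydroxyl, and the hydrogen-bonded but sufficiently acidic phenol displaces it in a 6-exo-tet closure, an intramolecular Mitsunobu etherification of the kind known for o-hydroxyaryl β-hydroxy ketones. C2 is set by SN2 inversion (3R carbinol → 2S) and C3 is carried over unchanged from the aldol reaction, so the syn aldol maps onto the trans-2,3-dimethyl ring as a kinetic result that does not depend on the small cis/trans energy difference. Site selectivity of the closure is secured because O1 is the only free phenol, the C5 oxygen being locked in the lactone. The neutral medium should hold back E1cB dehydration and the stereorandom oxa-Michael pathway that would follow it. The ether thus serves in turn as phenol protection in step 6, as the source of the C8 prenyl group and as the trigger of ring closure.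

Step 8
Reactants: 19 (4R,8S,9S)-5-methoxy-8,9-dimethyl-6-(3-methylbut-2-en-1-yl)-4-propyl-3,4,8,9-tetrahydro-2H,10H-pyrano[2,3-f]chromene-2,10-dione
Product: 21 (3R)-3-[(2S,3S)-5-hydroxy-7-methoxy-2,3-dimethyl-8-(3-methylbut-2-en-1-yl)-4-oxo-3,4-dihydro-2H-chromen-6-yl]hexanoic acid, via dilithium salt 20 (not isolated)
Conditions: LiOH (2.2 equiv), THF–H2O, 0 °C; then 1 M HCl to pH 3–4, 0 °C
Reagents that add atoms: lithium hydroxide, [Li+].[OH-]
Why: Saponification of the aryl lactone should be far faster than enolisation at C3, and the C5 phenoxide it releases is conjugated with the C4 ketone and shuts down epimerisation and retro-oxa-Michael opening, so all three centres are kept and the chelated C5-OH should not relactonise on cold acidification.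

Compound list
1 | 3,5-dimethoxyphenol | COc1cc(O)cc(OC)c1 | starting material
2 | ethyl 3-oxohexanoate | CCCC(=O)CC(=O)OCC | starting material
3 | 5,7-dimethoxy-4-propyl-2H-chromen-2-one | CCCC1=CC(=O)Oc2cc(OC)cc(OC)c12 | intermediate
4 | (4R)-2-[diethoxy(methyl)silyloxy]-5,7-dimethoxy-4-propyl-4H-chromene (silyl ketene acetal, not isolated) | CCC[C@@H]1C=C(O[Si](C)(OCC)OCC)Oc2cc(OC)cc(OC)c12 | intermediate
5 | (4R)-5,7-dimethoxy-4-propylchroman-2-one | CCC[C@@H]1CC(=O)Oc2cc(OC)cc(OC)c12 | intermediate
6 | propanoyl chloride | CCC(=O)Cl | starting material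
7 | (4R)-5,7-dimethoxy-8-propanoyl-4-propylchroman-2-one (not isolated) | CCC[C@@H]1CC(=O)Oc2c1c(OC)cc(OC)c2C(=O)CC | intermediate
8 | (4R)-7-hydroxy-5-methoxy-8-propanoyl-4-propylchroman-2-one | CCC[C@@H]1CC(=O)Oc2c1c(OC)cc(O)c2C(=O)CC | intermediate
9 | 2-methylbut-3-en-2-ol | C=CC(C)(C)O | starting material
10 | di-tert-butyl dicarbonate | CC(C)(C)OC(=O)OC(=O)OC(C)(C)C | starting material
11 | lithium 2-methylbut-3-en-2-olate (not isolated) | [Li+].[O-]C(C)(C)C=C | intermediate
12 | tert-butyl (2-methylbut-3-en-2-yl) carbonate | C=CC(C)(C)OC(=O)OC(C)(C)C | intermediate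
13 | (4R)-5-methoxy-7-[(2-methylbut-3-en-2-yl)oxy]-8-propanoyl-4-propylchroman-2-one | CCC[C@@H]1CC(=O)Oc2c1c(OC)cc(OC(C)(C)C=C)c2C(=O)CC | intermediate
14 | acetaldehyde | CC=O | starting material
15 | (Z)-enol diisopinocampheylborinate of 13 (not isolated) | CCC[C@@H]1CC(=O)Oc2c1c(OC)cc(OC(C)(C)C=C)c2/C(=C/C)OB([C@@H]1C[C@@H]2C[C@H]([C@H]1C)C2(C)C)[C@@H]1C[C@@H]2C[C@H]([C@H]1C)C2(C)C | intermediate
16 | O-diisopinocampheylboryl derivative of 17 (boron aldolate, not isolated) | CCC[C@@H]1CC(=O)Oc2c1c(OC)cc(OC(C)(C)C=C)c2C(=O)[C@@H](C)[C@@H](C)OB([C@@H]1C[C@@H]2C[C@H]([C@H]1C)C2(C)C)[C@@H]1C[C@@H]2C[C@H]([C@H]1C)C2(C)C | intermediate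
17 | (4R)-8-[(2S,3R)-3-hydroxy-2-methylbutanoyl]-5-methoxy-7-[(2-methylbut-3-en-2-yl)oxy]-4-propylchroman-2-one | CCC[C@@H]1CC(=O)Oc2c1c(OC)cc(OC(C)(C)C=C)c2C(=O)[C@@H](C)[C@@H](C)O | intermediate
18 | (4R)-7-hydroxy-8-[(2S,3R)-3-hydroxy-2-methylbutanoyl]-5-methoxy-6-(3-methylbut-2-en-1-yl)-4-propylchroman-2-one (not isolated) | CCC[C@@H]1CC(=O)Oc2c1c(OC)c(CC=C(C)C)c(O)c2C(=O)[C@@H](C)[C@@H](C)O | intermediate
19 | (4R,8S,9S)-5-methoxy-8,9-dimethyl-6-(3-methylbut-2-en-1-yl)-4-propyl-3,4,8,9-tetrahydro-2H,10H-pyrano[2,3-f]chromene-2,10-dione | CCC[C@@H]1CC(=O)Oc2c1c(OC)c(CC=C(C)C)c1c2C(=O)[C@@H](C)[C@H](C)O1 | intermediate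
20 | dilithium carboxylate-phenoxide of 21 (not isolated) | CCC[C@H](CC(=O)[O-])c1c([O-])c2c(c(CC=C(C)C)c1OC)O[C@@H](C)[C@H](C)C2=O.[Li+].[Li+] | intermediate
21 | (3R)-3-[(2S,3S)-5-hydroxy-7-methoxy-2,3-dimethyl-8-(3-methylbut-2-en-1-yl)-4-oxo-3,4-dihydro-2H-chromen-6-yl]hexanoic acid | CCC[C@H](CC(=O)O)c1c(O)c2c(c(CC=C(C)C)c1OC)O[C@@H](C)[C@H](C)C2=O | target

Total step count: 8. Longest linear sequence: 7 (steps 1, 2, 3, 5, 6, 7, 8).

Steps most likely to fail

1. Step 6.
- Risk: enolisation of the doubly ortho-substituted ketone by the bulky boron triflate may be slow. It may compete with enolisation of the lactone or with Lewis-acid ionisation of the tertiary ether. Reagent control of the aldehyde face may also be incomplete.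
- Fallback: starting from 13, an achiral dibutylboron triflate/i-Pr2NEt syn-aldol reaction with acetaldehyde gives 17 mixed with its (2R,3S)-configured syn diastereomer F1. Lipase-catalysed acetylation (Burkholderia cepacia lipase, vinyl acetate, t-BuOMe) should acylate only the (3R)-carbinol to the (2S,3R)-acetate F2, which is separated from unreacted F1 by chromatography. Lipase-catalysed methanolysis of F2 comes back to 17.

2. Step 5.
- Risk: the hydrogen-bonded phenol may be a poor nucleophile. Reversible ionisation of the product by Pd(0) may drain the tertiary ether into the linear O-prenyl isomer.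
- Fallback: starting from 8, copper-catalysed propargylation (3-chloro-3-methylbut-1-yne, CuCl2 cat., DBU, MeCN, 0 °C) gives the 1,1-dimethylpropargyl ether F3. Semi-hydrogenation over Lindlar catalyst (H2, quinoline, EtOAc) comes back to 13.

3. Step 2.
- Risk: hydride transfer to the electron-rich, peri-hindered β-carbon may be slow, facial selectivity may be modest, and over-reduction of the lactone may set in.
- Fallback: starting from 1, iminium-catalysed Friedel–Crafts alkylation/hemiacetalisation with (E)-hex-2-enal ((S)-α,α-diphenylprolinol trimethylsilyl ether, PhCO2H, CH2Cl2) builds the stereocentre by C–C bond formation and gives the lactol F4. Oxidation (TEMPO, PhI(OAc)2) comes back to 5, bypassing 3.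

Further compounds
F1 | step 6 | (4R)-8-[(2R,3S)-3-hydroxy-2-methylbutanoyl]-5-methoxy-7-[(2-methylbut-3-en-2-yl)oxy]-4-propylchroman-2-one | CCC[C@@H]1CC(=O)Oc2c1c(OC)cc(OC(C)(C)C=C)c2C(=O)[C@H](C)[C@H](C)O
F2 | step 6 | (4R)-8-[(2S,3R)-3-acetoxy-2-methylbutanoyl]-5-methoxy-7-[(2-methylbut-3-en-2-yl)oxy]-4-propylchroman-2-one | CCC[C@@H]1CC(=O)Oc2c1c(OC)cc(OC(C)(C)C=C)c2C(=O)[C@@H](C)[C@@H](C)OC(C)=O
F3 | step 5 | (4R)-5-methoxy-7-[(2-methylbut-3-yn-2-yl)oxy]-8-propanoyl-4-propylchroman-2-one | CCC[C@@H]1CC(=O)Oc2c1c(OC)cc(OC(C)(C)C#C)c2C(=O)CC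
F4 | step 2 | (4R)-5,7-dimethoxy-4-propylchroman-2-ol (both anomers) | CCC[C@@H]1CC(O)Oc2cc(OC)cc(OC)c12
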